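**Plan**
1. Retrosynthesis cuts, in order: the two aryl silyl ethers; the C7–H and C7–aryl bonds (hydride, then an aryllithium, on a lactone carbonyl); the temporary lactone bond C7–O9' together with the oxolane bond C8–C8', which lead back to a six-membered 5-diazo-oxan-4-one; C8'–C9' (formaldehyde aldol); C7'–C8' and O1–C9 (hetero-Diels–Alder on protected vanillin).
2. Forward: the oxanone ring O1–C7'–C8'–C7(=O)–C8–C9 is built first, the diazo group goes onto C8 and CH2OH onto C8', and photolysis then contracts the six-membered ring to the oxolane while a temporary lactone ring closes in the same operation; aryl addition, reduction and desilylation finish.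
3. Enabling feature: C7 is exocyclic on C8 of the oxolane (O1, C7', C8', C8, C9) and the CH2OH arm on the neighbouring C8' is cis to it. Raised to the carboxyl level, C7 is therefore exactly the carbon a Wolff contraction pushes out of the ring, and the cis arm can capture it as a cis-fused 3,7-dioxabicyclo[3.3.0]octan-2-one.
4. Stereochemistry: C7' from the chiral hetero-Diels–Alder catalyst; C8' trans to the aryl group in the enolate aldol (retained in the migration); C8 from the cis fusion of the temporary lactone; C7 from convex-face hydride delivery to the chelated ketone.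

Key step: step 5

Remark: lignan numbering (C7–C9, C7'–C9') is used for the target; six-membered intermediates are numbered O1, C2 (aryl carbon) to C6; Ar = 3-methoxy-4-(triisopropylsilyloxy)phenyl.
Assumption: (S)-BINOL is taken as the ligand antipode that gives the (S)-pyranone; if the sense of induction is the reverse, (R)-BINOL is used and nothing else changes.

Step 1
Reactants: 1 vanillin
Product: 2 3-methoxy-4-(triisopropylsilyloxy)benzaldehyde
Conditions: i-Pr3SiCl, imidazole, DMF, rt
Reagents that add atoms: triisopropylsilyl chloride, CC(C)[Si](Cl)(C(C)C)C(C)C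
Why: O-Silylation of the phenol masks the acidic OH for the enolate, aryllithium and hydride steps, and the bulky aryl silyl ether should survive base and mild acid yet leave with fluoride; no stereocenter is formed.

Step 2
Reactants: 2 3-methoxy-4-(triisopropylsilyloxy)benzaldehyde; 3 (E)-1-methoxy-3-(trimethylsilyloxy)buta-1,3-diene
Product: 5 (S)-2-Ar-2,3-dihydro-4H-pyran-4-one, via aldol adduct 4 (not isolated)
Conditions: Ti(OiPr)4 (10 mol%), (S)-BINOL (20 mol%), 4 Å MS, Et2O, −20 °C; then CF3CO2H, CH2Cl2, 0 °C
Reagents that add atoms: none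
Why: Catalytic enantioselective hetero-Diels–Alder reaction in its Mukaiyama aldol/cyclisation variant, in which the catalyst formed from Ti(OiPr)4 and BINOL binds the aldehyde and exposes one face to the terminal diene carbon, setting C2 (S, the later C7'), after which CF3CO2H closes adduct 4 by oxa-Michael addition with loss of methanol and the silyl group.

Step 3
Reactants: 5 (S)-2-Ar-2,3-dihydro-4H-pyran-4-one
Product: 8 (S)-5-diazo-2-Ar-oxan-4-one, via lithium enolate 6 (not isolated), via trifluoroacetyl ketone 7 (not isolated)
Conditions: LiBH(s-Bu)3 (L-Selectride), THF, −78 °C; CF3CO2CH2CF3, −78 °C; 5% aq HCl, crude carried on; then MsN3, Et3N, H2O, MeCN, rt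
Reagents that add atoms: methanesulfonyl azide, CS(=O)(=O)N=[N+]=[N-] (supplies the two diazo nitrogens); 2,2,2-trifluoroethyl trifluoroacetate, O=C(OCC(F)(F)F)C(F)(F)F (its acyl group is carried only by 7 and leaves again)
Why: Conjugate (1,4) hydride reduction of the vinylogous ester gives only the C4–C5 enolate 6, whose Claisen-type C-trifluoroacetylation to 7 and detrifluoroacetylative (Regitz-type) diazo transfer place the diazo group regiospecifically on C5; no stereocenter is formed and C2 is not touched.

Step 4
Reactants: 8 (S)-5-diazo-2-Ar-oxan-4-one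
Product: 10 (2S,3R)-5-diazo-3-(hydroxymethyl)-2-Ar-oxan-4-one (2,3-trans), via lithium enolate 9 (not isolated)
Conditions: LiN(SiMe3)2, THF, −78 °C; CH2O (monomeric, from cracked paraformaldehyde, THF solution), −78 °C; AcOH quench
Reagents that add atoms: formaldehyde, C=O
Why: Aldol addition of the α'-lithium enolate of an α-diazo ketone to formaldehyde, in which the electrophile approaches C3 anti to the neighbouring C2 aryl group and the trans (diequatorial) isomer is also the thermodynamic one, so C3 (the later C8') should be set as R while the proton-free diazo carbon cannot compete.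

Step 5
Reactants: 10 (2S,3R)-5-diazo-3-(hydroxymethyl)-2-Ar-oxan-4-one
Product: 12 (1R,5R,6S)-6-Ar-3,7-dioxabicyclo[3.3.0]octan-2-one (cis-fused; aryl exo), via ketene 11 (not isolated)
Conditions: hν (365 nm LED or Pyrex-filtered medium-pressure Hg lamp), dry degassed MeCN, 0.01 M, rt
Reagents that add atoms: none
Why: Irradiation of the s-cis-locked cyclic α-diazo ketone expels N2 with concerted 1,2-shift of C3 from the carbonyl carbon C4 to the diazo carbon C5 (Wolff rearrangement), which contracts the oxanone to the oxolane O1–C2–C3–C5–C6 and turns C4 into an exocyclic ketene carbon on C5; C3 migrates with retention, so the trans C2-aryl/C3-CH2OH relationship is carried over. The closest known reaction type is the photochemical Wolff ring contraction of cyclic α-diazo ketones, oxacyclic ones included, with capture of the ketene by a hydroxyl group to give an ester or lactone. The oxolane ring is closed by the 1,2-shift (new C3–C5 bond), and the lactone ring by 5-exo-dig addition of the C3 hydroxymethyl oxygen to the ketene carbonyl carbon. The new stereocenter (the former C5, C8 of the target) should take up its hydrogen on the face opposite the tether, because the cis-fused bicyclo[3.3.0] lactone is strongly preferred over the strained trans-fused one, so the temporary lactone fixes the cis relationship of the two side arms. The step needs ring contraction to win over 1,2-hydrogen shift from C6 and O–H insertion, which the fixed s-cis geometry of the diazo ketone favours, and intramolecular over intermolecular ketene capture, which high dilution in a dry aprotic solvent secures.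

Step 6
Reactants: 13 4-bromo-2-methoxyphenol
Product: 14 (4-bromo-2-methoxyphenoxy)triisopropylsilane
Conditions: i-Pr3SiCl, imidazole, DMF, rt
Reagents that add atoms: triisopropylsilyl chloride, CC(C)[Si](Cl)(C(C)C)C(C)C
Why: O-Silylation of the phenol as in step 1 removes the acidic proton so that the bromide can be lithiated; no stereocenter is formed.

Step 7
Reactants: 12 (1R,5R,6S)-6-Ar-3,7-dioxabicyclo[3.3.0]octan-2-one; 14 (4-bromo-2-methoxyphenoxy)triisopropylsilane
Product: 16 (1R,5R,6S)-2,6-di-Ar-3,7-dioxabicyclo[3.3.0]octan-2-ol (hemiketal; both C2 epimers), via aryllithium 15 (not isolated)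
Conditions: 14 (1.15 equiv), n-BuLi, THF, −78 °C; then 12, −78 °C; AcOH quench
Reagents that add atoms: none
Why: Bromine–lithium exchange gives aryllithium 15, which adds once to the γ-lactone carbonyl (1,2-addition) because the tetrahedral lithium alkoxide persists at −78 °C, so the C7–aryl bond is made and the tether is loosened to a hemiketal whose new center is erased in step 8.

Step 8
Reactants: 16 (1R,5R,6S)-2,6-di-Ar-3,7-dioxabicyclo[3.3.0]octan-2-ol
Product: 18 4,4'-bis(triisopropylsilyl) ether of the target [(2S,3R,4R)-oxolane with (R)-carbinol], via hydroxy ketone 17 (not isolated)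
Conditions: Zn(BH4)2, Et2O–THF, −30 → 0 °C; aqueous work-up
Reagents that add atoms: none
Why: Chelation-controlled hydride reduction of a hydroxy aryl ketone, in which the zinc alkoxide of the cis CH2O arm of open form 17 binds the ketone oxygen, the aryl group turns away from that arm, and hydride enters from the convex face past H-8, which should give the (7R) carbinol (the epimer whose aryl group would be endo if the second ring were closed).

Step 9
Reactants: 18 4,4'-bis(triisopropylsilyl) ether of the target
Product: 19 target
Conditions: Bu4NF (2.5 equiv), AcOH (2.5 equiv), THF, 0 °C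
Reagents that add atoms: none
Why: Fluoride-induced desilylation of the two aryl silyl ethers under acetic acid buffering avoids both acid-promoted benzylic ionisation (which would close the diol to a furofuran) and strongly basic phenoxide conditions, so no stereocenter is touched.

**Compound list**
1 | vanillin (4-hydroxy-3-methoxybenzaldehyde) | COc1cc(C=O)ccc1O | starting material
2 | 3-methoxy-4-(triisopropylsilyloxy)benzaldehyde | COc1cc(C=O)ccc1O[Si](C(C)C)(C(C)C)C(C)C | intermediate
3 | (E)-1-methoxy-3-(trimethylsilyloxy)buta-1,3-diene | CO/C=C/C(=C)O[Si](C)(C)C | starting material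
4 | (S,E)-1-methoxy-5-Ar-5-(trimethylsilyloxy)pent-1-en-3-one (Mukaiyama aldol adduct) | CO/C=C/C(=O)C[C@H](O[Si](C)(C)C)c1ccc(O[Si](C(C)C)(C(C)C)C(C)C)c(OC)c1 | intermediate (not isolated)
5 | (S)-2-Ar-2,3-dihydro-4H-pyran-4-one | COc1cc([C@H]2OC=CC(=O)C2)ccc1O[Si](C(C)C)(C(C)C)C(C)C | intermediate
6 | lithium (S)-2-Ar-3,6-dihydro-2H-pyran-4-olate (C4–C5 enolate) | COc1cc([C@H]2OCC=C(O[Li])C2)ccc1O[Si](C(C)C)(C(C)C)C(C)C | intermediate (not isolated)
7 | (S)-2-Ar-5-(trifluoroacetyl)oxan-4-one, drawn as its C4 enol | COc1cc([C@H]2OCC(C(=O)C(F)(F)F)=C(O)C2)ccc1O[Si](C(C)C)(C(C)C)C(C)C | intermediate (not isolated)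
8 | (S)-5-diazo-2-Ar-oxan-4-one | COc1cc([C@H]2OCC(=[N+]=[N-])C(=O)C2)ccc1O[Si](C(C)C)(C(C)C)C(C)C | intermediate
9 | lithium C3–C4 enolate of 8 | COc1cc([C@H]2OCC(=[N+]=[N-])C(O[Li])=C2)ccc1O[Si](C(C)C)(C(C)C)C(C)C | intermediate (not isolated)
10 | (2S,3R)-5-diazo-3-(hydroxymethyl)-2-Ar-oxan-4-one (2,3-trans) | COc1cc([C@H]2OCC(=[N+]=[N-])C(=O)[C@@H]2CO)ccc1O[Si](C(C)C)(C(C)C)C(C)C | intermediate
11 | (2S,3R)-2-Ar-3-(hydroxymethyl)-4-(oxomethylidene)oxolane (ring-contracted ketene) | COc1cc([C@H]2OCC(=C=O)[C@@H]2CO)ccc1O[Si](C(C)C)(C(C)C)C(C)C | intermediate (not isolated)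
12 | (1R,5R,6S)-6-Ar-3,7-dioxabicyclo[3.3.0]octan-2-one (cis-fused, aryl exo) | COc1cc([C@H]2OC[C@H]3[C@@H]2COC3=O)ccc1O[Si](C(C)C)(C(C)C)C(C)C | intermediate
13 | 4-bromo-2-methoxyphenol | COc1cc(Br)ccc1O | starting material
14 | (4-bromo-2-methoxyphenoxy)triisopropylsilane | COc1cc(Br)ccc1O[Si](C(C)C)(C(C)C)C(C)C | intermediate
15 | [3-methoxy-4-(triisopropylsilyloxy)phenyl]lithium | COc1cc([Li])ccc1O[Si](C(C)C)(C(C)C)C(C)C | intermediate (not isolated)
16 | (1R,5R,6S)-2,6-di-Ar-3,7-dioxabicyclo[3.3.0]octan-2-ol (hemiketal, both C2 epimers) | COc1cc([C@H]2OC[C@H]3[C@@H]2COC3(O)c4ccc(O[Si](C(C)C)(C(C)C)C(C)C)c(OC)c4)ccc1O[Si](C(C)C)(C(C)C)C(C)C | intermediate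
17 | (2S,3R,4R)-4-(Ar-carbonyl)-3-(hydroxymethyl)-2-Ar-oxolane (open hydroxy ketone; 2,3-trans, 3,4-cis) | COc1cc([C@H]2OC[C@H](C(=O)c3ccc(O[Si](C(C)C)(C(C)C)C(C)C)c(OC)c3)[C@@H]2CO)ccc1O[Si](C(C)C)(C(C)C)C(C)C | intermediate (not isolated)
18 | 4,4'-bis(triisopropylsilyl) ether of the target | COc1cc([C@H]2OC[C@H]([C@@H](O)c3ccc(O[Si](C(C)C)(C(C)C)C(C)C)c(OC)c3)[C@@H]2CO)ccc1O[Si](C(C)C)(C(C)C)C(C)C | intermediate
19 | (2S,3R,4R)-2-(4-hydroxy-3-methoxyphenyl)-4-[(R)-hydroxy(4-hydroxy-3-methoxyphenyl)methyl]-3-(hydroxymethyl)oxolane | COc1cc([C@H]2OC[C@H]([C@@H](O)c3ccc(O)c(OC)c3)[C@@H]2CO)ccc1O | target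

Total step count: 9. Longest linear sequence: 8 (steps 1–5 and 7–9); step 6 is a one-step side branch.

**Steps most likely to fail**

Step 8. What may go wrong is poor facial selectivity in the hydride addition: if the ketone reacts through the non-chelated rotamer, with its oxygen turned toward C9, hydride still enters past H-8 but the (7S) epimer results. The fallback sets out from lactone 12 and delivers the two C7 substituents in the reverse order. Reduction with i-Bu2AlH (CH2Cl2, −78 °C) should give the lactol (1R,5R,6S)-6-Ar-3,7-dioxabicyclo[3.3.0]octan-2-ol F1. An excess of aryllithium 15 (THF, −78 → 0 °C) then adds to its ring-opened aldehyde form (1,2-addition to a lactol) to give the diol directly. Because the aryl group now enters where hydride entered before, the same facial preference leads to the opposite C7 configuration. The route is rejoined at 18.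

Step 5. What may go wrong is diversion of the excited diazo ketone into 1,2-hydrogen shift from C6 or O–H insertion, or consumption of the ketene by intermolecular reactions before the tethered hydroxyl adds. The fallback sets out from 10, which is irradiated in methanol so that the solvent captures ketene 11 at once. This should give methyl (4R,5S)-4-(hydroxymethyl)-5-Ar-oxolane-3-carboxylate F2 as a mixture of epimers at the ester-bearing carbon. DBU in toluene then epimerises the ester α-carbon, and only the cis isomer can lactonise. Thermodynamic funnelling thus replaces tether-controlled protonation, and the route is rejoined at 12.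

Step 4. What may go wrong is β-elimination of the ring oxygen from the C3 lithium enolate (ring opening with loss of the C2 configuration), retro-aldol loss of formaldehyde, or a second hydroxymethylation. The fallback sets out from 8 and avoids a free basic enolate. Soft enolisation (Et3SiOTf, Et3N, CH2Cl2, 0 °C) should give the silyl enol ether (S)-5-diazo-2-Ar-4-(triethylsilyloxy)-5,6-dihydro-2H-pyran F3. A Lewis-acid-catalysed Mukaiyama aldol with aqueous formaldehyde (Sc(OTf)3 cat., THF–H2O, rt) then installs the hydroxymethyl group, again trans to the aryl group. The route is rejoined at 10.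

**Further compounds**
F1 | step 8 | (1R,5R,6S)-6-Ar-3,7-dioxabicyclo[3.3.0]octan-2-ol (lactol, both C2 epimers) | COc1cc([C@H]2OC[C@H]3[C@@H]2COC3O)ccc1O[Si](C(C)C)(C(C)C)C(C)C
F2 | step 5 | methyl (4R,5S)-4-(hydroxymethyl)-5-Ar-oxolane-3-carboxylate (both C3 epimers) | COc1cc([C@H]2OCC(C(=O)OC)[C@@H]2CO)ccc1O[Si](C(C)C)(C(C)C)C(C)C
F3 | step 4 | (S)-5-diazo-2-Ar-4-(triethylsilyloxy)-5,6-dihydro-2H-pyran | COc1cc([C@H]2OCC(=[N+]=[N-])C(O[Si](CC)(CC)CC)=C2)ccc1O[Si](C(C)C)(C(C)C)C(C)C
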